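**Retrosynthetic overview** (chain numbering: C3 = butenolide α-carbon, C7 and C11 = stereocenters, C14=C15 = Z-alkene)
1. C3–C4: target ⇒ terminal allyl group on C7 (9-BBN, Suzuki) + 3-bromofuran-2(5H)-one. The butenolide is the only ring; it is not built but taken over intact from furan-2(5H)-one and attached in the last step.
2. C5–C6 and C13–C14: allyl group ⇒ CH2Br + vinyl bromide; Z-allylic alcohol arm ⇒ vinyl group on C11 (9-BBN, Suzuki) + (Z)-3-iodo-2-methylprop-2-en-1-ol.
3. C9–C10: alkyl–alkyl Suzuki union of two four-carbon halides XCH2–CH(CH=CH2)–CH2OAc of opposite configuration (bromide ⇒ C6–C9, iodide ⇒ C10–C13).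
4. Key step: both halides ⇒ the two enantiomeric monoacetates of one prochiral diol, 2-vinylpropane-1,3-diol. The enantiotopic-group-selective O-acetylation (C–O bond formation) sets C7 and C11 and puts the two acetates of the target in place.
5. Diol ⇒ diethyl ethylidenemalonate (deconjugation, reduction).

Assumption: porcine pancreatic lipase acetylates 2-vinylpropane-1,3-diol to the (R)-monoacetate and the (S,S)-ligand zinc catalyst gives the (S)-monoacetate; if either sense proves opposite, the mirror-image ligand is used or the two catalysts exchange their tasks, and no other step changes.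

**Step 1**
Reactants: 1 diethyl 2-ethylidenemalonate
Product: 3 diethyl 2-vinylmalonate, via lithium dienolate 2 (not isolated)
Conditions: LiN(SiMe3)2, THF, −78 °C; then AcOH, −78 °C → rt
Reagents that add atoms: none
Why: Deconjugative protonation: the base removes a γ-proton to give the delocalised malonate dienolate, and kinetic protonation at the α-carbon gives the β,γ-unsaturated vinylmalonate; no stereocenter is formed.

**Step 2**
Reactants: 3 diethyl 2-vinylmalonate
Product: 4 2-vinylpropane-1,3-diol
Conditions: LiAlH4, Et2O, −40 → 0 °C (ester added to the hydride); H2O, aq NaOH work-up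
Reagents that add atoms: none
Why: LiAlH4 reduction of both esters to the prochiral 1,3-diol, with inverse addition in the cold so that reduction outruns enolisation of the acidic malonate C–H; no stereocenter yet.

**Step 3**
Reactants: 4 2-vinylpropane-1,3-diol
Product: 5 (S)-2-(hydroxymethyl)but-3-en-1-yl acetate
Conditions: Et2Zn (10 mol%), (S,S)-L (5 mol%), isopropenyl acetate (3 equiv), toluene, −20 °C; L = 2,6-bis({(2S)-2-[bis(3,5-di-tert-butylphenyl)(hydroxy)methyl]pyrrolidin-1-yl}methyl)-4-methylphenol
Reagents that add atoms: isopropenyl acetate, CC(=C)OC(C)=O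
Why: Proposed new method: a dinuclear zinc alkoxide catalyst (Et2Zn plus the new bulky ProPhenol-type ligand L) binds the diol as a bridging mono-alkoxide, holds isopropenyl acetate on the second zinc and passes the acetyl group inside the chiral pocket to only one of the two enantiotopic CH2O groups, so that this C–O bond formation sets the stereocenter that becomes C11 (acetone loss makes it irreversible, the small vinyl group sits in the open quadrant); the closest known reaction type is the dinuclear zinc ProPhenol desymmetrising benzoylation of 2-aryl- and 2-methylpropane-1,3-diols by vinyl benzoate, and new here are acetyl transfer, the 2-alkenyl diol and the ligand.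

**Step 4**
Reactants: 4 2-vinylpropane-1,3-diol
Product: 6 (R)-2-(hydroxymethyl)but-3-en-1-yl acetate
Conditions: porcine pancreatic lipase, vinyl acetate, THF, 25 °C
Reagents that add atoms: vinyl acetate, C=COC(C)=O
Why: Lipase-catalysed desymmetrisation (enantiotopic-group-selective transesterification of a prochiral 2-substituted propane-1,3-diol): the enzyme acetylates only one CH2OH, which sets the stereocenter that becomes C7, and tautomerisation of the vinyl alcohol to acetaldehyde makes the step irreversible.

**Step 5**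
Reactants: 5 (S)-2-(hydroxymethyl)but-3-en-1-yl acetate
Product: 7 (R)-2-(iodomethyl)but-3-en-1-yl acetate
Conditions: I2, PPh3, imidazole, CH2Cl2, 0 °C
Reagents that add atoms: iodine, II
Why: Appel-type iodination (PPh3, I2, imidazole) turns the primary alcohol into the iodide under near-neutral conditions and at once, so that no 1,3-acetyl migration can erode the stereocenter, which is not touched (the descriptor changes only because CH2I outranks CH2OAc).

**Step 6**
Reactants: 6 (R)-2-(hydroxymethyl)but-3-en-1-yl acetate
Product: 8 (S)-2-(bromomethyl)but-3-en-1-yl acetate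
Conditions: CBr4, PPh3, CH2Cl2, 0 °C
Reagents that add atoms: tetrabromomethane, BrC(Br)(Br)Br
Why: Appel bromination (PPh3, CBr4) of the primary alcohol under neutral conditions; the stereocenter is not touched and, with the hydroxyl gone, acetyl migration is no longer possible.

**Step 7**
Reactants: 9 prop-2-yn-1-ol
Product: 11 (Z)-3-iodo-2-methylprop-2-en-1-ol, via alkenylmagnesium alkoxide 10 (not isolated)
Conditions: MeMgBr (2.5 equiv), CuI (10 mol%), THF, −10 °C → rt; then I2, −10 °C
Reagents that add atoms: methylmagnesium bromide, C[Mg]Br; iodine, II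
Why: Copper-catalysed anti-carbomagnesiation of the propargylic alkoxide (Duboudin-type carbometalation) puts the methyl group on the inner carbon and magnesium on the terminal carbon cis to CH2O in a five-membered chelate, and iodinolysis with retention gives the Z vinyl iodide.

**Step 8**
Reactants: 7 (R)-2-(iodomethyl)but-3-en-1-yl acetate; 11 (Z)-3-iodo-2-methylprop-2-en-1-ol
Product: 13 (R,Z)-7-hydroxy-2-(iodomethyl)-6-methylhept-5-en-1-yl acetate, via B-alkyl-9-BBN adduct 12 (not isolated)
Conditions: 9-BBN (1.05 equiv), THF, 0 °C → rt; then 11, Pd(dppf)Cl2 (5 mol%), AsPh3, Cs2CO3, DMF/H2O, rt, dark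
Reagents that add atoms: none
Why: B-alkyl Suzuki–Miyaura coupling: 9-BBN adds anti-Markovnikov to the vinyl group and the primary alkylborane couples with the vinyl iodide with retention of the Z geometry, zerovalent palladium inserting into the vinyl C–I bond far faster than into the unactivated alkyl C–I bond; the stereocenter is not touched.

**Step 9**
Reactants: 8 (S)-2-(bromomethyl)but-3-en-1-yl acetate; 13 (R,Z)-7-hydroxy-2-(iodomethyl)-6-methylhept-5-en-1-yl acetate
Product: 15 (2S,6R)-2-(bromomethyl)-6-[(Z)-5-hydroxy-4-methylpent-3-en-1-yl]heptane-1,7-diyl diacetate, via B-alkyl-9-BBN adduct 14 (not isolated)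
Conditions: 9-BBN (1.0 equiv), THF, 0 °C → rt; then 13 (0.85 equiv), Pd(OAc)2 (5 mol%), PCy3 (10 mol%), K3PO4·H2O, THF, rt
Reagents that add atoms: none
Why: Alkyl–alkyl Suzuki–Miyaura coupling (Pd(OAc)2/PCy3 system of Fu): the borane made from the vinyl group of 8 couples with the primary iodide of 13, which adds to the electron-rich zerovalent palladium much faster than the bromide carried by 14 and 15, so the C9–C10 bond forms without self-coupling and both stereocenters come in unchanged.

**Step 10**
Reactants: 15 (2S,6R)-2-(bromomethyl)-6-[(Z)-5-hydroxy-4-methylpent-3-en-1-yl]heptane-1,7-diyl diacetate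
Product: 16 (2R,6R)-2-[(Z)-5-hydroxy-4-methylpent-3-en-1-yl]-6-(prop-2-en-1-yl)heptane-1,7-diyl diacetate
Conditions: vinyl bromide (1 M in THF, 3 equiv), NiBr2(dme) (10 mol%), 4,4'-di-tert-butyl-2,2'-bipyridine (10 mol%), Mn powder, NaI (cat.), DMA, rt
Reagents that add atoms: vinyl bromide, C=CBr
Why: Nickel-catalysed reductive cross-electrophile coupling (Weix type): nickel takes up vinyl bromide by oxidative addition and the alkyl bromide as a radical, Mn closes the cycle, acetates and the free alcohol are tolerated, and because the radical sits on the CH2 group the neighbouring stereocenter is not touched.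

**Step 11**
Reactants: 17 furan-2(5H)-one
Product: 19 3-bromofuran-2(5H)-one, via trans-dibromolactone 18 (not isolated)
Conditions: Br2, CH2Cl2, 40 °C; then Et3N, 0 °C
Reagents that add atoms: bromine, BrBr
Why: Bromine adds across the butenolide C=C and triethylamine then removes HBr by E1cB elimination (the acidic α-H goes, the β-bromide leaves), which leaves the bromine on the α-carbon.

**Step 12**
Reactants: 16 (2R,6R)-2-[(Z)-5-hydroxy-4-methylpent-3-en-1-yl]-6-(prop-2-en-1-yl)heptane-1,7-diyl diacetate; 19 3-bromofuran-2(5H)-one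
Product: 21 (2R,6R)-2-[(Z)-5-hydroxy-4-methylpent-3-en-1-yl]-6-[3-(2-oxo-2,5-dihydrofuran-3-yl)propyl]heptane-1,7-diyl diacetate, via bis-boron adduct 20 (not isolated)
Conditions: 9-BBN (2.1 equiv), THF, 0 °C → rt; then 19, Pd(dppf)Cl2 (5 mol%), AsPh3, aq K3PO4, DMF, rt
Reagents that add atoms: none
Why: B-alkyl Suzuki–Miyaura coupling: 9-BBN hydroborates only the monosubstituted alkene (the trisubstituted alkene is inert at room temperature, the hydroxyl is held as a borinate) and the primary alkylborane couples with the α-bromobutenolide under mild base to give the 3-alkylbutenolide, with no stereocenter touched.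

**Compound list**
1 | diethyl 2-ethylidenemalonate | CCOC(=O)C(=CC)C(=O)OCC | starting material
2 | lithium dienolate of 3 (lithium 1-ethoxy-2-(ethoxycarbonyl)buta-1,3-dien-1-olate) | [Li+].CCOC(=O)C(C=C)=C([O-])OCC | intermediate
3 | diethyl 2-vinylmalonate | CCOC(=O)C(C=C)C(=O)OCC | intermediate
4 | 2-vinylpropane-1,3-diol | OCC(CO)C=C | intermediate
5 | (S)-2-(hydroxymethyl)but-3-en-1-yl acetate | CC(=O)OC[C@@H](C=C)CO | intermediate
6 | (R)-2-(hydroxymethyl)but-3-en-1-yl acetate | CC(=O)OC[C@H](C=C)CO | intermediate
7 | (R)-2-(iodomethyl)but-3-en-1-yl acetate | CC(=O)OC[C@@H](C=C)CI | intermediate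
8 | (S)-2-(bromomethyl)but-3-en-1-yl acetate | CC(=O)OC[C@H](C=C)CBr | intermediate
9 | prop-2-yn-1-ol | OCC#C | starting material
10 | bromomagnesium (Z)-3-(bromomagnesio)-2-methylprop-2-en-1-olate | Br[Mg]/C=C(/C)CO[Mg]Br | intermediate
11 | (Z)-3-iodo-2-methylprop-2-en-1-ol | I/C=C(/C)CO | intermediate
12 | (R)-4-(9-borabicyclo[3.3.1]nonan-9-yl)-2-(iodomethyl)butyl acetate | CC(=O)OC[C@H](CI)CCB1C2CCCC1CCC2 | intermediate
13 | (R,Z)-7-hydroxy-2-(iodomethyl)-6-methylhept-5-en-1-yl acetate | CC(=O)OC[C@H](CI)CC/C=C(/C)CO | intermediate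
14 | (S)-4-(9-borabicyclo[3.3.1]nonan-9-yl)-2-(bromomethyl)butyl acetate | CC(=O)OC[C@H](CCB1C2CCCC1CCC2)CBr | intermediate
15 | (2S,6R)-2-(bromomethyl)-6-[(Z)-5-hydroxy-4-methylpent-3-en-1-yl]heptane-1,7-diyl diacetate | CC(=O)OC[C@@H](CBr)CCC[C@@H](COC(C)=O)CC/C=C(/C)CO | intermediate
16 | (2R,6R)-2-[(Z)-5-hydroxy-4-methylpent-3-en-1-yl]-6-(prop-2-en-1-yl)heptane-1,7-diyl diacetate | CC(=O)OC[C@@H](CC=C)CCC[C@@H](COC(C)=O)CC/C=C(/C)CO | intermediate
17 | furan-2(5H)-one | O=C1OCC=C1 | starting material
18 | trans-3,4-dibromodihydrofuran-2(3H)-one (racemic, one enantiomer drawn) | O=C1OC[C@H](Br)[C@H]1Br | intermediate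
19 | 3-bromofuran-2(5H)-one | O=C1OCC=C1Br | intermediate
20 | (2S,6R)-2-[3-(9-borabicyclo[3.3.1]nonan-9-yl)propyl]-6-[(Z)-5-(9-borabicyclo[3.3.1]nonan-9-yloxy)-4-methylpent-3-en-1-yl]heptane-1,7-diyl diacetate | CC(=O)OC[C@@H](CCCB1C2CCCC1CCC2)CCC[C@@H](COC(C)=O)CC/C=C(/C)COB1C2CCCC1CCC2 | intermediate
21 | (2R,6R)-2-[(Z)-5-hydroxy-4-methylpent-3-en-1-yl]-6-[3-(2-oxo-2,5-dihydrofuran-3-yl)propyl]heptane-1,7-diyl diacetate (CNP0139404.2) | CC(=O)OC[C@@H](CCCC1=CCOC1=O)CCC[C@H](CC/C=C(/C)CO)COC(C)=O | target

**Totals**
Total step count: 12. Longest linear sequence: 8 steps (steps 1, 2, 3, 5, 8, 9, 10, 12).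

**Three steps most likely to fail**

Step 3 (the proposed new zinc-catalysed acetylation; the risks are modest enantioselectivity with the small vinyl group and acetyl migration on the catalyst). The fallback uses known enzyme chemistry, sets out from 4 and comes back at 5. Diol 4 is acetylated on both hydroxyls (Ac2O, pyridine) to 2-vinylpropane-1,3-diyl diacetate F1. Porcine pancreatic lipase in pH 7 phosphate buffer then hydrolyses one of the two enantiotopic acetates. The enzyme attacks the same arm that it acetylates in step 4, so the acetate left behind sits on the other arm and the product is 5, at the cost of one more step.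

Step 9 (alkyl–alkyl Suzuki union; the risks are slow oxidative addition at the β-branched iodide and competing reaction of the bromide). The fallback reverses the polarity so that the branched partner is the nucleophile; it sets out from 7 and 8, also takes the place of step 8, and comes back at 15. HBr with AIBN in hexane adds anti-Markovnikov to the vinyl group of 8 to give (S)-4-bromo-2-(bromomethyl)butyl acetate F2. Zinc dust with LiCl in THF inserts into the C–I bond of 7 to give [(R)-2-(acetoxymethyl)but-3-en-1-yl]zinc iodide F3. A Negishi alkyl–alkyl coupling (Pd2(dba)3, PCyp3, N-methylimidazole, THF/NMP, 80 °C) joins F3 to the unbranched CH2Br of F2, the β-branched CH2Br reacting much more slowly, and gives (2S,6R)-2-(bromomethyl)-6-vinylheptane-1,7-diyl diacetate F4. Its vinyl group is hydroborated with 9-BBN to (2S,6S)-6-[2-(9-borabicyclo[3.3.1]nonan-9-yl)ethyl]-2-(bromomethyl)heptane-1,7-diyl diacetate F5, which is coupled with 11 under the conditions of step 8 to give 15.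

Step 12 (last-step Suzuki coupling onto a base-sensitive α-bromobutenolide). The fallback builds the butenolide by an ene reaction instead of a cross-coupling; it sets out from 16 and comes back at 21. The allyl group of 16 and ethyl 4-hydroxybut-2-ynoate F6 (commercial) undergo the ruthenium-catalysed Alder-ene addition of Trost (CpRu(cod)Cl, MeOH, reflux), the new C–C bond forming at the α-carbon of the ynoate. The primary adduct, ethyl (Z)-4-hydroxybut-2-enoate carrying at C2 the (E)-prop-2-en-1-yl-linked chain of 16 F7, lactonises in the flask to (2R,6R)-2-[(Z)-5-hydroxy-4-methylpent-3-en-1-yl]-6-[(E)-3-(2-oxo-2,5-dihydrofuran-3-yl)prop-1-en-1-yl]heptane-1,7-diyl diacetate F8. The new disubstituted C5=C6 alkene is then hydrogenated selectively with RhCl(PPh3)3 and H2 (benzene/EtOH, rt), which leaves the trisubstituted alkene and the butenolide alone and gives 21.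

**Further compounds**
F1 | step 3 | 2-vinylpropane-1,3-diyl diacetate | CC(=O)OCC(C=C)COC(C)=O
F2 | step 9 | (S)-4-bromo-2-(bromomethyl)butyl acetate | CC(=O)OC[C@H](CCBr)CBr
F3 | step 9 | [(R)-2-(acetoxymethyl)but-3-en-1-yl]zinc iodide | CC(=O)OC[C@@H](C=C)C[Zn]I
F4 | step 9 | (2S,6R)-2-(bromomethyl)-6-vinylheptane-1,7-diyl diacetate | CC(=O)OC[C@@H](CBr)CCC[C@@H](COC(C)=O)C=C
F5 | step 9 | (2S,6S)-6-[2-(9-borabicyclo[3.3.1]nonan-9-yl)ethyl]-2-(bromomethyl)heptane-1,7-diyl diacetate | CC(=O)OC[C@@H](CBr)CCC[C@@H](COC(C)=O)CCB1C2CCCC1CCC2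
F6 | step 12 | ethyl 4-hydroxybut-2-ynoate | CCOC(=O)C#CCO
F7 | step 12 | ethyl (Z)-4-hydroxybut-2-enoate carrying at C2 the (E)-prop-2-en-1-yl-linked chain of 16 (Alder-ene adduct, not isolated) | CC(=O)OC[C@@H](/C=C/C/C(C(=O)OCC)=C/CO)CCC[C@H](CC/C=C(/C)CO)COC(C)=O
F8 | step 12 | (2R,6R)-2-[(Z)-5-hydroxy-4-methylpent-3-en-1-yl]-6-[(E)-3-(2-oxo-2,5-dihydrofuran-3-yl)prop-1-en-1-yl]heptane-1,7-diyl diacetate | CC(=O)OC[C@@H](/C=C/CC1=CCOC1=O)CCC[C@H](CC/C=C(/C)CO)COC(C)=O
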